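**Retrosynthetic overview**

1. Numbering: azonine N(8)–C1–C2–C3=C4–C12–C11–C10–C9; cyclopentanone C4–C5(=O)–C6–C7–C12; cyclohexane C7–C12–C13(OAc)–C14–C15(Me)(OAc)–C16.
2. The strategy rests on the quaternary carbon C12, the one atom common to the six-, five- and nine-membered rings and bonded to C4 of the exocyclic C4=C3 enone (C2 cis to C12). A single C12–C4 bond made across the 12-membered ring C12-C11-C10-C9-N-C1-C2-C3-C4-C5-C6-C7 therefore forms the cyclopentane and the azonine in one event.
3. The macrocyclic alkyne is opened at N–C1 (sulfonamide Mitsunobu closure), then at C7–C6 (Mukaiyama–Michael addition of a 2-silyloxy enyne, which also leaves the C12=C13 silyl enol ether) and at C11–C12 (B-alkyl Suzuki coupling on a 2-iodoenone).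
4. The cyclohexenone with the C15 methyl carbinol is drawn from (−)-quinic acid (carboxyl carbon becomes the methyl group, the lactone-forming carbinol becomes C13).
5. Ring order: cyclohexane (chiral pool), then the 12-membered ring, then the five- and nine-membered rings together. End game: C13 reduction with N-detosylation, N-formylation, two acetylations, C5 oxidation.

Key step: step 22

Remark on the chemistry (assumption): a free N–H sulfonamide on the C12 side chain of the cyclohexenone would be expected to close by 6-endo aza-Michael addition under the basic coupling and the acidic Michael conditions, so the nitrogen is carried as N-Boc-N-tosyl from step 11 to step 19. The temporary C5 carbinol is set as (S) only for homogeneity, since it is oxidized at the end.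

**Route**

Step 1
Reactants: 1 (−)-quinic acid
Product: 2 3,4-O-isopropylidene-1,5-quinide (acetonide γ-lactone, all stereocentres of 1 retained)
Conditions: 2,2-dimethoxypropane, TsOH·H2O (cat.), acetone, reflux
Reagents that add atoms: 2,2-dimethoxypropane, COC(C)(C)OC
Why: Acid-catalysed acetalization takes the cis 3,4-diol while the carboxyl lactonizes onto the cis 5-hydroxyl, a standard one-pot protection of quinic acid.

Step 2
Reactants: 2 3,4-O-isopropylidene-1,5-quinide
Product: 3 acetonide triol (C1 hydroxymethyl carbinol, C5-OH free; quinic acid numbering)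
Conditions: NaBH4, EtOH, 0 °C → rt
Reagents that add atoms: none
Why: Borohydride reduction of the strained bicyclic lactone should open it to the primary alcohol and release the C5 hydroxyl without touching the acetonide.

Step 3
Reactants: 3 acetonide triol
Product: 4 primary p-toluenesulfonate of the triol
Conditions: TsCl (1.05 equiv), pyridine, CH2Cl2, 0 °C
Reagents that add atoms: p-toluenesulfonyl chloride, Cc1ccc(cc1)S(Cl)(=O)=O
Why: Selective sulfonylation, since the primary hydroxyl should react well before the ring-bound secondary one and the tertiary one is inert.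

Step 4
Reactants: 4 primary p-toluenesulfonate
Product: 6 acetonide-protected methyl carbinol diol (C1 methyl and C1-OH; C5-OH trans to the acetonide oxygens), via spiro-epoxide 5 (not isolated)
Conditions: LiEt3BH (excess), THF, 0 °C → 60 °C
Reagents that add atoms: none
Why: Reductive deoxygenation through an epoxide: the tertiary alkoxide displaces the neighbouring tosylate (3-exo-tet, no conformational demand, so it should outrun closure of the C5 alkoxide to a bridged ether, which needs the diaxial chair) and hydride then opens the epoxide at its CH2 by SN2, leaving the C1 configuration untouched.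

Step 5
Reactants: 6 acetonide-protected methyl carbinol diol
Product: 7 acetonide β-hydroxy ketone (ketone at the former C5, the later C13)
Conditions: Dess–Martin periodinane, NaHCO3, CH2Cl2, 0 °C → rt
Reagents that add atoms: none
Why: Dess–Martin oxidation of the only secondary alcohol under buffered, base-free conditions should avoid β-elimination of the acetonide oxygen; the tertiary carbinol cannot be oxidized.

Step 6
Reactants: 7 acetonide β-hydroxy ketone
Product: 8 tertiary triethylsilyl ether of the acetonide ketone
Conditions: Et3SiOTf, 2,6-lutidine, CH2Cl2, −78 °C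
Reagents that add atoms: triethylsilyl triflate, CC[Si](CC)(CC)OS(=O)(=O)C(F)(F)F
Why: Silyl triflate with lutidine is the standard silylation of a hindered tertiary alcohol and at −78 °C should be faster than enol silylation of the ketone.

Step 7
Reactants: 8 tertiary triethylsilyl ether
Product: 9 3-hydroxy-5-methyl-5-(triethylsilyloxy)cyclohexanone (hydroxyl cis to the silyloxy group)
Conditions: SmI2 (2.5 equiv), THF/MeOH, −78 °C
Reagents that add atoms: none
Why: Divalent samarium reduces the ketone to a ketyl that expels the α-alkoxy substituent (reductive α-heteroatom cleavage), methanol protonates the samarium enolate and the hemiketal alkoxide loses acetone to leave the β-hydroxy ketone.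

Step 8
Reactants: 9 3-hydroxy-5-methyl-5-(triethylsilyloxy)cyclohexanone
Product: 11 (S)-5-methyl-5-(triethylsilyloxy)cyclohex-2-enone, via mesylate 10 (not isolated)
Conditions: MsCl, Et3N, CH2Cl2, 0 °C → rt
Reagents that add atoms: none
Why: Mesylation followed by E1cB elimination through the α-CH2 gives the conjugated enone, the tertiary silyloxy group being a far poorer leaving group.

Step 9
Reactants: 11 (S)-5-methyl-5-(triethylsilyloxy)cyclohex-2-enone
Product: 12 (S)-2-iodo-5-methyl-5-(triethylsilyloxy)cyclohex-2-enone
Conditions: I2, pyridine, CH2Cl2, 0 °C → rt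
Reagents that add atoms: iodine, II
Why: α-Iodination of a cycloalkenone by conjugate addition of pyridine, iodination of the enolate and elimination, which places iodine on the later C12.

Step 10
Reactants: 13 allylamine
Product: 14 N-allyl-4-methylbenzenesulfonamide
Conditions: TsCl, Et3N, CH2Cl2, 0 °C
Reagents that add atoms: p-toluenesulfonyl chloride, Cc1ccc(cc1)S(Cl)(=O)=O
Why: Straightforward N-sulfonylation of a primary amine.

Step 11
Reactants: 14 N-allyl-4-methylbenzenesulfonamide
Product: 15 tert-butyl allyl(tosyl)carbamate
Conditions: Boc2O, Et3N, DMAP (cat.), CH2Cl2, rt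
Reagents that add atoms: di-tert-butyl dicarbonate, CC(C)(C)OC(=O)OC(=O)OC(C)(C)C
Why: DMAP-catalysed acylation of the acidic sulfonamide N–H masks the nitrogen so that it cannot add to the enone in the next two bond-forming steps.

Step 12
Reactants: 15 tert-butyl allyl(tosyl)carbamate and 12 (S)-2-iodo-5-methyl-5-(triethylsilyloxy)cyclohex-2-enone
Product: 17 (S)-2-[3-(N-Boc-N-tosylamino)propyl]-5-methyl-5-(triethylsilyloxy)cyclohex-2-enone, via B-alkyl-9-BBN 16 (not isolated)
Conditions: 15, 9-BBN, THF, 0 °C → rt; then 12, PdCl2(dppf) (5 mol %), AsPh3, Cs2CO3, DMF/THF/H2O, rt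
Reagents that add atoms: none
Why: Anti-Markovnikov hydroboration followed by B-alkyl Suzuki–Miyaura coupling with the 2-iodoenone forms the C11–C12 bond; the allyl alkene is consumed before palladium is added, so allylic ionization of the imide-like nitrogen is excluded.

Step 13
Reactants: 18 but-3-yn-1-ol and 19 acetyl chloride
Product: 20 but-3-ynyl acetate
Conditions: Et3N, DMAP (cat.), CH2Cl2, 0 °C
Reagents that add atoms: none
Why: Simple O-acylation of the primary alcohol.

Step 14
Reactants: 20 but-3-ynyl acetate and 19 acetyl chloride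
Product: 21 6-acetoxyhex-3-yn-2-one
Conditions: PdCl2(PPh3)2 (2 mol %), CuI (4 mol %), Et3N (1.2 equiv), THF, rt
Reagents that add atoms: none
Why: Acyl Sonogashira coupling of the acid chloride with the terminal alkyne gives the methyl ynone without a strong base that the acetate would not tolerate.

Step 15
Reactants: 21 6-acetoxyhex-3-yn-2-one
Product: 22 5-(tert-butyldimethylsilyloxy)hex-5-en-3-ynyl acetate (2-silyloxy enyne)
Conditions: t-BuMe2SiOTf, Et3N, CH2Cl2, 0 °C
Reagents that add atoms: tert-butyldimethylsilyl triflate, CC(C)(C)[Si](C)(C)OS(=O)(=O)C(F)(F)F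
Why: Soft enolization (silyl triflate with amine) of a ketone whose only α-hydrogens are on the methyl group gives the terminal silyl enol ether, the ester being much slower to enolize.

Step 16
Reactants: 17 (S)-2-[3-(N-Boc-N-tosylamino)propyl]-5-methyl-5-(triethylsilyloxy)cyclohex-2-enone and 22 5-(tert-butyldimethylsilyloxy)hex-5-en-3-ynyl acetate
Product: 23 Michael adduct: ynone side chain at C7 cis to the C15 silyloxy group, C12=C13 tert-butyldimethylsilyl enol ether, N-Boc-N-tosyl chain on C12
Conditions: HNTf2 (5 mol %), CH2Cl2, −78 °C; Et3N quench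
Reagents that add atoms: none
Why: Silyl-cation-catalysed Mukaiyama–Michael addition in which t-BuMe2SiNTf2 formed in situ activates the enone, the CH2 terminus of 22 bonds to C7 and the silyl group passes to O13, trapping the enolate regiospecifically as the C12=C13 enol ether; axial attack on the half-chair with the C15 methyl pseudo-equatorial should place the new C7–C6 bond cis to the pseudo-axial silyloxy group (the smaller syn-axial partner) and trans to the methyl.

Step 17
Reactants: 23 Michael adduct
Product: 24 (5S)-propargylic alcohol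
Conditions: Ru[(S,S)-TsNCHPhCHPhNH](p-cymene) (2 mol %), i-PrOH, rt
Reagents that add atoms: none
Why: Noyori asymmetric transfer hydrogenation of an alkynyl ketone under neutral conditions is catalyst-controlled and should give the (S) carbinol by analogy with other ynones, leaving alkyne, silyl enol ether, acetate and carbamate untouched.

Step 18
Reactants: 24 (5S)-propargylic alcohol
Product: 25 C5 tert-butyldimethylsilyl ether (N-Boc retained)
Conditions: t-BuMe2SiCl, imidazole, DMF, rt
Reagents that add atoms: tert-butyldimethylsilyl chloride, CC(C)(C)[Si](C)(C)Cl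
Why: Standard silylation of the secondary propargylic alcohol, so that C5 stays a non-polarizing sp3 ether during the gold step.

Step 19
Reactants: 25 C5 tert-butyldimethylsilyl ether
Product: 27 N–H tosylamide acetate (C5 silyl ether and C12=C13 silyl enol ether intact), via trimethylsilyl carbamate 26 (not isolated)
Conditions: Me3SiOTf, 2,6-lutidine, CH2Cl2, 0 °C; then MeOH
Reagents that add atoms: none
Why: Silyl-triflate-mediated cleavage of the tert-butyl carbamate (loss of isobutene to the silyl carbamate, then methanolysis and decarboxylation) removes the Boc group under the non-protic, lutidine-buffered conditions in which silyl enol ethers are themselves made and therefore survive.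

Step 20
Reactants: 27 N–H tosylamide acetate
Product: 28 seco sulfonamide alcohol (free C1-OH and N–H)
Conditions: K2CO3, MeOH, 0 °C → rt
Reagents that add atoms: none
Why: Mild methanolysis of the primary acetate; the hindered tetrasubstituted tert-butyldimethylsilyl enol ether and the silyl ethers should tolerate brief carbonate treatment.

Step 21
Reactants: 28 seco sulfonamide alcohol
Product: 29 12-membered aza-cycloalkyne fused at C7/C12 to the cyclohexenyl silyl ether
Conditions: n-Bu3P, TMAD, toluene (0.002 M, slow addition), rt → 60 °C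
Reagents that add atoms: none
Why: Intramolecular Mitsunobu N-alkylation of the tosylamide, using the more basic TMAD/n-Bu3P betaine for this weakly acidic N–H, should close the ring at N–C1 under high dilution, the alkyne and the planar sulfonamide keeping transannular strain low; no stereocentre is involved.

Step 22
Reactants: 29 12-membered aza-cycloalkyne
Product: 30 tricyclic C13 ketone with the C12 quaternary centre, the C4=C3 alkene (C2 cis to C12), the C5 silyl ether and N-tosyl
Conditions: [(2-biphenylyl)(t-Bu)2P]AuCl (5 mol %), AgSbF6 (5 mol %), CH2Cl2/MeOH (10:1), 0.01 M, rt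
Reagents that add atoms: none
Why: Proposed new method: the cationic phosphine complex of monovalent gold π-activates the C3≡C4 alkyne from the periphery of the macrocycle, the C12 terminus of the silyl enol ether attacks C4 anti to gold, methanol takes the silyl group from the oxocarbenium to reveal the C13 ketone, and protodeauration of the C3 vinylgold with retention leaves H trans and C2 cis to C12; the closest known reaction type is the gold-catalysed 5-exo-dig carbocyclization of silyl enol ethers onto tethered alkynes (Conia-ene type), which builds quaternary centres but has not been run across a macrocyclic internal alkyne. The cyclopentane (C12, C4, C5, C6, C7) closes 5-exo-dig through the C7–C6–C5 tether, and the azonine (C12, C4, C3, C2, C1, N, C9, C10, C11) arises in the same event by transannular contraction of the 12-membered ring, so it is never closed end to end. C12 is controlled by C7, because a three-atom tether can reach only the face of the enol ether that gives the cis-fused hydrindanone, and the anti carbometalation fixes the cis in-ring alkene geometry. The step needs attack at C4 (5-exo) and not at C3 (6-endo, which would leave an eight-membered co-ring); the short tether, the absence of a polarizing C5 carbonyl and the regiodefined enol ether from step 16 should secure this, and the phosphine on gold can be varied to reinforce it.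

Step 23
Reactants: 30 tricyclic C13 ketone
Product: 31 secondary amine with the C13 equatorial alcohol (cis to the C15 oxygen)
Conditions: Na, NH3(l), THF, t-BuOH, −78 °C; NH4Cl
Reagents that add atoms: none
Why: Dissolving-metal reduction cleaves the N–S bond by electron transfer and reduces the ketone under thermodynamic control to the equatorial C13 alcohol, which in the chair holding the C15 silyloxy group and C6 equatorial is cis to the C15 oxygen as required; a hydride reagent would have to pass the axial C15 methyl, whereas silyl ethers and the isolated alkene are inert at −78 °C.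

Step 24
Reactants: 31 secondary amine with the C13 alcohol
Product: 32 N-formyl C13 alcohol
Conditions: HCO2CH2CF3, THF, 50 °C
Reagents that add atoms: 2,2,2-trifluoroethyl formate, O=COCC(F)(F)F
Why: Aminolysis of an activated formate ester is selective for the amine over the secondary alcohol.

Step 25
Reactants: 32 N-formyl C13 alcohol
Product: 33 N-formyl C13,C15-diol (C5 silyl ether retained)
Conditions: PPTS, MeOH, rt → 40 °C
Reagents that add atoms: none
Why: Mild acid methanolysis should remove the triethylsilyl ether well before the much more acid-stable secondary tert-butyldimethylsilyl ether at C5.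

Step 26
Reactants: 33 N-formyl C13,C15-diol
Product: 34 N-formyl C13,C15-diacetate C5 silyl ether
Conditions: Ac2O, Et3N, DMAP, CH2Cl2, rt → 40 °C
Reagents that add atoms: acetic anhydride, CC(=O)OC(C)=O
Why: DMAP-catalysed acylation esterifies the secondary alcohol at once and, with excess reagent and time, the equatorial tertiary methyl carbinol as well.

Step 27
Reactants: 34 N-formyl diacetate C5 silyl ether
Product: 35 (5S)-allylic alcohol diacetate
Conditions: HF·pyridine, pyridine, THF, 0 °C → rt
Reagents that add atoms: none
Why: Buffered fluoride desilylation frees the allylic alcohol without acyl migration or ester cleavage.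

Step 28
Reactants: 35 (5S)-allylic alcohol diacetate
Product: 36 target CNP0137427.1
Conditions: Dess–Martin periodinane, NaHCO3, CH2Cl2, 0 °C → rt
Reagents that add atoms: none
Why: Dess–Martin oxidation of the only free hydroxyl gives the cross-conjugated cyclopentenone; the alkene cannot isomerize because C12 is quaternary and the ring enforces the cis in-ring geometry.

**Compound list**

1 | (−)-quinic acid | C1[C@H]([C@H]([C@@H](C[C@@]1(C(=O)O)O)O)O)O | starting material
2 | 3,4-O-isopropylidene-1,5-quinide | O=C1O[C@@H]2C[C@@]1(O)C[C@H]3OC(C)(C)O[C@@H]23 | intermediate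
3 | acetonide triol (C1 hydroxymethyl carbinol, C5-OH) | OC[C@@]1(O)C[C@@H](O)[C@@H]2OC(C)(C)O[C@@H]2C1 | intermediate
4 | primary p-toluenesulfonate of 3 | Cc1ccc(cc1)S(=O)(=O)OC[C@@]1(O)C[C@@H](O)[C@@H]2OC(C)(C)O[C@@H]2C1 | intermediate
5 | spiro-epoxide (not isolated) | C1O[C@@]12C[C@@H](O)[C@@H]3OC(C)(C)O[C@@H]3C2 | intermediate
6 | acetonide-protected methyl carbinol diol | C[C@@]1(O)C[C@@H](O)[C@@H]2OC(C)(C)O[C@@H]2C1 | intermediate
7 | acetonide β-hydroxy ketone | C[C@@]1(O)CC(=O)[C@@H]2OC(C)(C)O[C@@H]2C1 | intermediate
8 | tertiary triethylsilyl ether of 7 | C[C@@]1(O[Si](CC)(CC)CC)CC(=O)[C@@H]2OC(C)(C)O[C@@H]2C1 | intermediate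
9 | 3-hydroxy-5-methyl-5-(triethylsilyloxy)cyclohexanone (OH cis to OSiEt3) | C[C@@]1(O[Si](CC)(CC)CC)CC(=O)C[C@H](O)C1 | intermediate
10 | mesylate of 9 (not isolated) | C[C@@]1(O[Si](CC)(CC)CC)CC(=O)C[C@H](OS(C)(=O)=O)C1 | intermediate
11 | (S)-5-methyl-5-(triethylsilyloxy)cyclohex-2-enone | O=C1C=CC[C@](C)(O[Si](CC)(CC)CC)C1 | intermediate
12 | (S)-2-iodo-5-methyl-5-(triethylsilyloxy)cyclohex-2-enone | O=C1C(I)=CC[C@](C)(O[Si](CC)(CC)CC)C1 | intermediate
13 | allylamine | C=CCN | starting material
14 | N-allyl-4-methylbenzenesulfonamide | C=CCNS(=O)(=O)c1ccc(C)cc1 | intermediate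
15 | tert-butyl allyl(tosyl)carbamate | C=CCN(C(=O)OC(C)(C)C)S(=O)(=O)c1ccc(C)cc1 | intermediate
16 | B-[3-(N-Boc-N-tosylamino)propyl]-9-BBN (not isolated) | CC(C)(C)OC(=O)N(CCCB1C2CCCC1CCC2)S(=O)(=O)c1ccc(C)cc1 | intermediate
17 | (S)-2-[3-(N-Boc-N-tosylamino)propyl]-5-methyl-5-(triethylsilyloxy)cyclohex-2-enone | O=C1C(CCCN(C(=O)OC(C)(C)C)S(=O)(=O)c2ccc(C)cc2)=CC[C@](C)(O[Si](CC)(CC)CC)C1 | intermediate
18 | but-3-yn-1-ol | C#CCCO | starting material
19 | acetyl chloride | CC(Cl)=O | starting material
20 | but-3-ynyl acetate | C#CCCOC(C)=O | intermediate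
21 | 6-acetoxyhex-3-yn-2-one | CC(=O)C#CCCOC(C)=O | intermediate
22 | 5-(tert-butyldimethylsilyloxy)hex-5-en-3-ynyl acetate | C=C(O[Si](C)(C)C(C)(C)C)C#CCCOC(C)=O | intermediate
23 | Michael adduct (ynone, C12=C13 silyl enol ether, N-Boc-N-tosyl) | CC(C)(C)[Si](C)(C)OC1=C(CCCN(C(=O)OC(C)(C)C)S(=O)(=O)c2ccc(C)cc2)[C@H](CC(=O)C#CCCOC(C)=O)C[C@](C)(O[Si](CC)(CC)CC)C1 | intermediate
24 | (5S)-propargylic alcohol | CC(C)(C)[Si](C)(C)OC1=C(CCCN(C(=O)OC(C)(C)C)S(=O)(=O)c2ccc(C)cc2)[C@H](C[C@H](O)C#CCCOC(C)=O)C[C@](C)(O[Si](CC)(CC)CC)C1 | intermediate
25 | C5 tert-butyldimethylsilyl ether (N-Boc) | CC(C)(C)[Si](C)(C)OC1=C(CCCN(C(=O)OC(C)(C)C)S(=O)(=O)c2ccc(C)cc2)[C@H](C[C@H](O[Si](C)(C)C(C)(C)C)C#CCCOC(C)=O)C[C@](C)(O[Si](CC)(CC)CC)C1 | intermediate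
26 | trimethylsilyl carbamate (not isolated) | CC(C)(C)[Si](C)(C)OC1=C(CCCN(C(=O)O[Si](C)(C)C)S(=O)(=O)c2ccc(C)cc2)[C@H](C[C@H](O[Si](C)(C)C(C)(C)C)C#CCCOC(C)=O)C[C@](C)(O[Si](CC)(CC)CC)C1 | intermediate
27 | N–H tosylamide acetate | CC(C)(C)[Si](C)(C)OC1=C(CCCNS(=O)(=O)c2ccc(C)cc2)[C@H](C[C@H](O[Si](C)(C)C(C)(C)C)C#CCCOC(C)=O)C[C@](C)(O[Si](CC)(CC)CC)C1 | intermediate
28 | seco sulfonamide alcohol | CC(C)(C)[Si](C)(C)OC1=C(CCCNS(=O)(=O)c2ccc(C)cc2)[C@H](C[C@H](O[Si](C)(C)C(C)(C)C)C#CCCO)C[C@](C)(O[Si](CC)(CC)CC)C1 | intermediate
29 | 12-membered aza-cycloalkyne | CC(C)(C)[Si](C)(C)OC1=C2CCCN(S(=O)(=O)c3ccc(C)cc3)CCC#C[C@@H](O[Si](C)(C)C(C)(C)C)C[C@@H]2C[C@](C)(O[Si](CC)(CC)CC)C1 | intermediate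
30 | tricyclic C13 ketone (N-tosyl, C5 silyl ether) | O=C1C[C@@](C)(O[Si](CC)(CC)CC)C[C@H]2C[C@H](O[Si](C)(C)C(C)(C)C)/C3=C/CCN(S(=O)(=O)c4ccc(C)cc4)CCC[C@@]321 | intermediate
31 | secondary amine with C13 equatorial alcohol | O[C@H]1C[C@@](C)(O[Si](CC)(CC)CC)C[C@H]2C[C@H](O[Si](C)(C)C(C)(C)C)/C3=C/CCNCCC[C@@]321 | intermediate
32 | N-formyl C13 alcohol | O[C@H]1C[C@@](C)(O[Si](CC)(CC)CC)C[C@H]2C[C@H](O[Si](C)(C)C(C)(C)C)/C3=C/CCN(C=O)CCC[C@@]321 | intermediate
33 | N-formyl C13,C15-diol | O[C@H]1C[C@@](C)(O)C[C@H]2C[C@H](O[Si](C)(C)C(C)(C)C)/C3=C/CCN(C=O)CCC[C@@]321 | intermediate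
34 | N-formyl diacetate C5 silyl ether | CC(=O)O[C@H]1C[C@@](C)(OC(C)=O)C[C@H]2C[C@H](O[Si](C)(C)C(C)(C)C)/C3=C/CCN(C=O)CCC[C@@]321 | intermediate
35 | (5S)-allylic alcohol diacetate | CC(=O)O[C@H]1C[C@@](C)(OC(C)=O)C[C@H]2C[C@H](O)/C3=C/CCN(C=O)CCC[C@@]321 | intermediate
36 | CNP0137427.1, (7S,12S,13S,15S) in the numbering used here | CC(=O)O[C@H]1C[C@@](C)(OC(C)=O)C[C@H]2CC(=O)/C3=C/CCN(C=O)CCC[C@@]321 | target

**Step count**

Total: 28 steps. Longest linear sequence: 23 steps from (−)-quinic acid (steps 1–9, 12, 16–28).

**Steps most likely to fail**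

Step 22 (new method). The silyl enol ether may be protodesilylated before the C–C bond forms, attack may go to C3 (6-endo), or the macrocycle may not reach a conformation that brings C12 over C4. The fallback uses known chemistry and sets out from 27. The same cationic gold catalyst in CH2Cl2/MeOH should effect the established open-chain 5-exo-dig cyclization of the silyl enol ether onto the tethered alkyne. This should give the cis-hydrindanone acetate F1, with C12 and the alkene geometry set as in the main route. Methanolysis (K2CO3, MeOH) should give the hydroxy sulfonamide F2. An intramolecular Mitsunobu N-alkylation (n-Bu3P, TMAD, toluene, high dilution) then closes the nine-membered ring end to end at N–C1, helped by the cis alkene, and rejoins the route at 30.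

Step 21. Intermolecular alkylation may outrun closure of the 12-membered ring, or the activated homopropargylic alcohol may eliminate to an enyne, the tosylamide being a borderline Mitsunobu acid. The fallback sets out from 28. Mesylation (MsCl, Et3N, CH2Cl2, 0 °C) should give the primary mesylate F3. Sulfonamide alkylation under cesium carbonate (Cs2CO3, n-Bu4NI cat., DMF, 0.002 M, 50 °C) replaces the redox condensation by an SN2 closure on a preformed electrophile and comes back at 29.

Step 16. The alkynyl-substituted enol ether is a weak nucleophile and the 2-alkylated enone a hindered acceptor, so addition may be slow, with desilylation of the donor, oligomerization through the product ynone or loss of facial selectivity on warming. The fallback sets out from 17 and uses the much more nucleophilic ketene silyl thioacetal 1-(ethylthio)-1-(tert-butyldimethylsilyloxy)ethene F4, made from S-ethyl thioacetate with LDA and t-BuMe2SiCl. Under the same silyl-cation catalysis at −78 °C this should give the S-ethyl thioester silyl enol ether F5 with the same facial preference. A palladium/copper-mediated coupling of the thiol ester with the terminal alkyne 20 (PdCl2(dppf), tri(2-furyl)phosphine, CuI, Et3N, DMF, 50 °C) then installs the ynone and comes back at 23.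

**Further compounds**

F1 | step 22 | open-chain cyclization product: cis-hydrindanone with exocyclic alkene (C2 cis to C12), acetate and N–H tosylamide chains | O=C1C[C@@](C)(O[Si](CC)(CC)CC)C[C@H]2C[C@H](O[Si](C)(C)C(C)(C)C)/C(=C/CCOC(C)=O)[C@]21CCCNS(=O)(=O)c1ccc(C)cc1
F2 | step 22 | hydroxy sulfonamide from F1 | O=C1C[C@@](C)(O[Si](CC)(CC)CC)C[C@H]2C[C@H](O[Si](C)(C)C(C)(C)C)/C(=C/CCO)[C@]21CCCNS(=O)(=O)c1ccc(C)cc1
F3 | step 21 | primary mesylate of 28 | CC(C)(C)[Si](C)(C)OC1=C(CCCNS(=O)(=O)c2ccc(C)cc2)[C@H](C[C@H](O[Si](C)(C)C(C)(C)C)C#CCCOS(C)(=O)=O)C[C@](C)(O[Si](CC)(CC)CC)C1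
F4 | step 16 | 1-(ethylthio)-1-(tert-butyldimethylsilyloxy)ethene | C=C(SCC)O[Si](C)(C)C(C)(C)C
F5 | step 16 | S-ethyl thioester with C12=C13 silyl enol ether | CC(C)(C)[Si](C)(C)OC1=C(CCCN(C(=O)OC(C)(C)C)S(=O)(=O)c2ccc(C)cc2)[C@H](CC(=O)SCC)C[C@](C)(O[Si](CC)(CC)CC)C1
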